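Perrottetin E is disconnected at the two aryl–carbon bonds where its ethano bridges meet the diaryl ether core: C-4 of the para-disubstituted ring B, para to the bridging oxygen, and the carbon of the trisubstituted ring C that is para to the phenolic oxygen and meta to the bridging oxygen. These are the two positions of 2-phenoxyanisole most open to electrophilic attack, so a single twofold Friedel–Crafts acylation with [3-(mesyloxy)phenyl]acetyl chloride attaches both two-carbon arms, as ketones, to an ether core that carries no carbon substituent beforehand. The precursor is the O-methylated diaryl ether itself; the sulfonate keeps the reagent's own ring inert. Ketone deoxygenation and two deprotections complete the route.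

Key step: step 4

Remark on the chemistry: perrottetin E has no stereocentre and no stereogenic double bond, so the target is taken as the achiral compound drawn and no stereocontrol is needed.

**Step 1**
Reactants: 1 guaiacol (2-methoxyphenol); 2 iodobenzene
Product: 3 2-phenoxyanisole (1-methoxy-2-phenoxybenzene)
Conditions: CuI (10 mol %), picolinic acid (20 mol %), K3PO4 (2 equiv), DMSO, 90 °C
Reagents that add atoms: none
Why: Ullmann-type copper-catalysed C–O coupling, in which the Cu(I)/picolinate system arylates ortho-substituted phenoxides such as guaiacolate with aryl iodides under mild base and neither partner carries another reactive group.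

**Step 2**
Reactants: 4 (3-hydroxyphenyl)acetic acid
Product: 5 [3-(methanesulfonyloxy)phenyl]acetic acid
Conditions: MsCl (1.5 equiv), 2 M NaOH (aq)/THF, 0 °C, pH kept ≥ 11; then HCl to pH 1
Reagents that add atoms: methanesulfonyl chloride, CS(=O)(=O)Cl
Why: Schotten–Baumann O-sulfonylation, in which the phenoxide is far more nucleophilic than the carboxylate towards the sulfonyl chloride in cold aqueous alkali, any carboxylic–sulfonic mixed anhydride is hydrolysed back at once, and the aryl mesylate survives cold dilute hydroxide until acidification.

**Step 3**
Reactants: 5 [3-(methanesulfonyloxy)phenyl]acetic acid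
Product: 6 [3-(methanesulfonyloxy)phenyl]acetyl chloride
Conditions: (COCl)2 (1.3 equiv), cat. DMF, CH2Cl2, 0 °C → rt; evaporate, use crude
Reagents that add atoms: oxalyl chloride, O=C(Cl)C(Cl)=O
Why: Standard acid chloride formation through the chloroiminium species generated from oxalyl chloride and catalytic DMF, which gives only gaseous by-products and leaves an aryl mesylate untouched.

**Step 4**
Reactants: 3 2-phenoxyanisole (1 equiv); 6 [3-(methanesulfonyloxy)phenyl]acetyl chloride (2.3 equiv)
Product: 8 bis-ketone 3-{2-[4-(2-methoxy-5-{[3-(methanesulfonyloxy)phenyl]acetyl}phenoxy)phenyl]-2-oxoethyl}phenyl methanesulfonate, via ring-C monoketone 7 (not isolated)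
Conditions: AlCl3 (5 equiv), CH2Cl2, 0 °C → rt (6 and AlCl3 premixed, 3 added last); ice/1 M HCl
Reagents that add atoms: none
Why: AlCl3 ionises 6 to an arylacetylium ion, which should attack ring C of 3 at the carbon para to the methoxy oxygen through a Wheland intermediate to give monoketone 7, after which a second acylium ion attacks ring B of 7 at the carbon para to the bridging oxygen. The closest known reaction type is the Friedel–Crafts acylation of anisoles and of diphenyl ether (including its 4,4'-bis-acylation) with arylacetyl chlorides to deoxybenzoins. No ring is closed and no stereocentre is formed. The selectivity needed on ring C, para to OMe and not para to the aryloxy oxygen, rests on the methoxy oxygen donating into ring C alone whereas the bridging oxygen divides its lone pair between two rings; on ring B the only activated and unhindered site is para to that oxygen. Each ketone, bound to AlCl3, shuts down only the ring that carries it, and because the ring-C acyl group sits meta to the bridging oxygen it does not drain that oxygen's donation into ring B, so the second acylation should still proceed. The meta-mesyloxy group is inert to AlCl3, deactivates the reagent's own ring against self-acylation and disfavours loss of CO from the acylium ion to a benzyl cation.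

**Step 5**
Reactants: 8 bis-ketone
Product: 9 3-{2-[4-(2-methoxy-5-{2-[3-(methanesulfonyloxy)phenyl]ethyl}phenoxy)phenyl]ethyl}phenyl methanesulfonate
Conditions: Et3SiH (6 equiv), TFA, 0 °C → 50 °C
Reagents that add atoms: none
Why: Ionic hydrogenation, in which each protonated aryl ketone takes hydride from the silane, the resulting benzylic alcohol ionises in TFA to a cation stabilised by the para oxygen substituent (methoxy on ring C, aryloxy on ring B) and is reduced again to CH2, while sulfonates and ethers are untouched by TFA.

**Step 6**
Reactants: 9 bis(mesylate) methyl ether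
Product: 10 3-{2-[4-(5-[2-(3-hydroxyphenyl)ethyl]-2-methoxyphenoxy)phenyl]ethyl}phenol
Conditions: KOH (6 equiv), MeOH/H2O (3:1), reflux; then 2 M HCl
Reagents that add atoms: none
Why: Alkaline hydrolysis of aryl sulfonate esters by hydroxide attack at sulfur should release the two phenoxides, and the methyl ether, the diaryl ether and the bibenzyl chains are inert to hot aqueous-methanolic KOH.

**Step 7**
Reactants: 10 ring-C O-methyl perrottetin E
Product: 11 perrottetin E, 4-[2-(3-hydroxyphenyl)ethyl]-2-{4-[2-(3-hydroxyphenyl)ethyl]phenoxy}phenol
Conditions: BBr3 (4 equiv), CH2Cl2, −78 °C → 0 °C; then H2O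
Reagents that add atoms: none
Why: Lewis-acid ether cleavage, in which BBr3 coordinates the methoxy oxygen and bromide removes the methyl group by SN2, whereas the diaryl ether has no sp3 carbon on oxygen and cannot be cleaved this way, and aqueous work-up hydrolyses the aryloxyboranes to the three free phenols.

**Compound list**
1 | guaiacol (2-methoxyphenol) | COc1ccccc1O | starting material
2 | iodobenzene | Ic1ccccc1 | starting material
3 | 2-phenoxyanisole (1-methoxy-2-phenoxybenzene) | COc1ccccc1Oc1ccccc1 | intermediate
4 | (3-hydroxyphenyl)acetic acid | OC(=O)Cc1cccc(O)c1 | starting material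
5 | [3-(methanesulfonyloxy)phenyl]acetic acid | CS(=O)(=O)Oc1cccc(CC(O)=O)c1 | intermediate
6 | [3-(methanesulfonyloxy)phenyl]acetyl chloride | CS(=O)(=O)Oc1cccc(CC(Cl)=O)c1 | intermediate
7 | 3-[2-(4-methoxy-3-phenoxyphenyl)-2-oxoethyl]phenyl methanesulfonate (ring-C monoketone) | COc1ccc(C(=O)Cc2cccc(OS(C)(=O)=O)c2)cc1Oc1ccccc1 | intermediate (not isolated)
8 | 3-{2-[4-(2-methoxy-5-{[3-(methanesulfonyloxy)phenyl]acetyl}phenoxy)phenyl]-2-oxoethyl}phenyl methanesulfonate (bis-ketone) | COc1ccc(C(=O)Cc2cccc(OS(C)(=O)=O)c2)cc1Oc1ccc(C(=O)Cc2cccc(OS(C)(=O)=O)c2)cc1 | intermediate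
9 | 3-{2-[4-(2-methoxy-5-{2-[3-(methanesulfonyloxy)phenyl]ethyl}phenoxy)phenyl]ethyl}phenyl methanesulfonate | COc1ccc(CCc2cccc(OS(C)(=O)=O)c2)cc1Oc1ccc(CCc2cccc(OS(C)(=O)=O)c2)cc1 | intermediate
10 | 3-{2-[4-(5-[2-(3-hydroxyphenyl)ethyl]-2-methoxyphenoxy)phenyl]ethyl}phenol | COc1ccc(CCc2cccc(O)c2)cc1Oc1ccc(CCc2cccc(O)c2)cc1 | intermediate
11 | perrottetin E | Oc1cccc(CCc2ccc(Oc3cc(CCc4cccc(O)c4)ccc3O)cc2)c1 | target

**Step count**
Total steps: 7. Longest linear sequence: 6 steps (4 → 5 → 6 → 8 → 9 → 10 → 11).

**Steps most likely to fail**

Step 4. Three processes could spoil it: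
- positional control on ring C could erode through attack para to the bridging oxygen;
- the reaction could stall after the first acylation as the Lewis acid is tied up by the ketone, sulfonates and ethers;
- the methyl ether could be cleaved by the Lewis acid and the phenol then O-acylated.

The fallback gives up the twofold C–H acylation of the preformed ether. It sets out from acid chloride 6 and guaiacol 1 and comes back at 8. Acid chloride 6 would first acylate fluorobenzene (AlCl3, fluorobenzene as solvent, 0 °C → rt, para-selective) to give 1-(4-fluorophenyl)-2-[3-(methanesulfonyloxy)phenyl]ethan-1-one F1. Its fluoride, activated by the para carbonyl, would be displaced by guaiacol 1 (K2CO3, DMF, 90 °C, SNAr) to give 3-{2-[4-(2-methoxyphenoxy)phenyl]-2-oxoethyl}phenyl methanesulfonate F2, in which ring B already carries its arm. One Friedel–Crafts acylation of F2 with 6 (AlCl3, CH2Cl2) then has to occur on ring C only. The bridging oxygen is now conjugated with the para-acyl group of ring B and is a weak donor towards ring C, so the methoxy group alone should direct the attack and bis-ketone 8 should result.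

Step 5. Deoxygenation could stop at the less stabilised ring-B carbinol, its trifluoroacetate or the stilbene, or the benzylic cations could be captured by an electron-rich ring. The fallback replaces the cationic silane reduction by hydride reduction followed by catalytic hydrogenolysis. It sets out from 8 and comes back at 9. NaBH4 (MeOH/THF, 0 °C) would reduce both ketones to the bis(carbinol) 3-{2-hydroxy-2-[4-(5-{1-hydroxy-2-[3-(methanesulfonyloxy)phenyl]ethyl}-2-methoxyphenoxy)phenyl]ethyl}phenyl methanesulfonate F3, a mixture of diastereomers whose carbinol centres are removed next. Hydrogenolysis of the two benzylic C–O bonds (H2, Pd/C, AcOH, cat. HClO4, rt) should then give 9 with the aryl mesylates intact.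

Step 2. Chemoselectivity could be lost through activation of the carboxylate and ester oligomerisation, or hydrolysis of the sulfonyl chloride could outrun sulfonylation. The fallback masks the acid first. It sets out from 4 and comes back at 5. Fischer esterification (MeOH, cat. H2SO4, reflux) would give methyl (3-hydroxyphenyl)acetate F4. Mesylation under anhydrous conditions (MsCl, Et3N, CH2Cl2, 0 °C) would give methyl [3-(methanesulfonyloxy)phenyl]acetate F5. Acid hydrolysis of the ester (6 M HCl, dioxane, 90 °C), to which an aryl mesylate is stable, should deliver 5.

**Further compounds**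
F1 | step 4 | 1-(4-fluorophenyl)-2-[3-(methanesulfonyloxy)phenyl]ethan-1-one | CS(=O)(=O)Oc1cccc(CC(=O)c2ccc(F)cc2)c1
F2 | step 4 | 3-{2-[4-(2-methoxyphenoxy)phenyl]-2-oxoethyl}phenyl methanesulfonate | COc1ccccc1Oc1ccc(C(=O)Cc2cccc(OS(C)(=O)=O)c2)cc1
F3 | step 5 | 3-{2-hydroxy-2-[4-(5-{1-hydroxy-2-[3-(methanesulfonyloxy)phenyl]ethyl}-2-methoxyphenoxy)phenyl]ethyl}phenyl methanesulfonate (mixture of diastereomers, stereocentres undefined) | COc1ccc(C(O)Cc2cccc(OS(C)(=O)=O)c2)cc1Oc1ccc(C(O)Cc2cccc(OS(C)(=O)=O)c2)cc1
F4 | step 2 | methyl (3-hydroxyphenyl)acetate | COC(=O)Cc1cccc(O)c1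
F5 | step 2 | methyl [3-(methanesulfonyloxy)phenyl]acetate | COC(=O)Cc1cccc(OS(C)(=O)=O)c1
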